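The bench chemist's rule comes first: treat a rising yield as a first-order approach to its plateau, and call it finished after a few time constants.

| flask | D | G | J | remark | time |
|---|---|---|---|---|---|
| north-west | 0.50 M | 0.041 M (fed, over 10 h) | 94 mM (held) | run made earlier |  |
| west | 0.50 M | 0.078 M (fed, over 10 h) | 94 mM (held) | run made earlier |  |
| theta | 0.50 M | 0.0500 M (fed, over 10 h) | 94 mM (held) |  | 12 h |
| eta | 0.50 M | 0.0300 M | 94 mM | everything together at the start | 12 h |

- north-west (time / h: E / %): 1.50: 23.9; 3.00: 38.5; 5.00: 48.6; 6.00: 50.1; 8.00: 54.0; 10.0: 54.4; 12.0: 53.9
- west (time / h: E / %): 0.667: 11.9; 2.00: 30.5; 3.00: 39.5; 5.00: 48.5; 8.00: 53.8; 10.0: 54.4; 12.0: 53.5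

(each reading ± 0.5 percentage points)

- which of the two ends with the higher amount of E, in percent of the D charged ("neither" if they lie within 2 percentage points) (theta / eta / neither)
- E at the end, in percent of the D charged, theta
- E at the end, in percent of the D charged, eta

- the earlier runs were read with a standard deviation of 0.5 percentage points

1. Take the plateau from the north-west run: 54.4% at 10.0 h. The first north-west reading then gives a rise time of 2.59 h, the time constant of the gap between E and its plateau.

2. Repeat this with the first west reading, which gives 2.70 h. The west charge of G is twice the north-west charge, yet the two readings of the rise time lie close together.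

3. Apply the rule. At 12 h theta and eta have each had 4.63 rise times, so the gap is 0.53 points, about one reading's scatter. My own reckoning is therefore 53.9% for theta and for eta alike.

4. Find the border with ratios. Theta's G is 1.22 of the north-west charge, inside the tested span. Eta's is 0.732 of it, below that span, and it goes in at the start. In time, the asked time over the last reading time is 1.00, so the rule has no readings beyond it. Those last readings lie 0.5 points and 0.9 points under the ones at 10.0 h, too close to the scatter to show whether control has passed from rise to loss.

5. Read the forecast: neither, with theta at 54% (52.5% to 55.5%) and eta at 53.5% (46% to 56.5%). Its ground is “The plateau looks set by D and J, through equilibrium or a fixed split, not by G.” For eta it stands slightly below my figure.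

6. Now read the flask: theta gives 54.0% and eta 54.0%, so the answer is neither.

    D + Q ⇌ E (K = 25.0 L mol⁻¹, k = 0.0380 L mol⁻¹ min⁻¹)
    Q + G → X (k = 0.550 L mol⁻¹ min⁻¹)
    J ⇌ Q, rate k3*(csat - [Q]) (kL = 0.600 min⁻¹)
    D + E → L (k = 0.00180 L mol⁻¹ min⁻¹)

7. At 12.0 h eta makes E more slowly than it uses E up, at 0.359 of that rate, so E in eta is there a falling intermediate, not at rest. Take the neighbour, eta left until 50 h. It has had 19.3 rise times, and the rule still gives 54.4%. That flask holds 33.4% of the D charged as E and 53.0% as L.

The runs come from a simulation on assumed constants; noise was put on by code.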